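The route rests on cutting the O–C5' bond of the 2,5-dihydrofuran ring (O–C8'–C7'=C6'–C5', fused to the cyclohexane at C5'/C6'), whose oxygen bridges C8' and the quaternary C5'. That pattern is a trans-7',8'-vinyl oxirane of a β-ring diene after a 1,3-oxygen shift. One copper-catalysed step closes the furan ring, forms the quaternary C5'–O centre and moves the alkene to C6'=C7', while C8' is carried over untouched from a Sharpless epoxidation. The precursor is the pivalate of a (2S,3S)-epoxy alcohol carrying the (R)-4-silyloxy-2,6,6-trimethylcyclohexenyl group. The bicycle is then grown to a C15 phosphonium salt and joined through C10-dialdehyde to a (3S,5R,6S)-triol C15 salt.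

Key step: step 6

Remark: carotenoid locants are used (primed for the furanoid half); TBS = tert-butyldimethylsilyl, Piv = pivaloyl. The C10-dialdehyde, the stabilised ylide, the C5 phosphonate and both diethyl tartrates are taken as purchasable. The C8' descriptor changes from S (oxirane) to R (dihydrofuran) only because C7' loses its oxygen; no bond to C8' is broken.

Step 1
Reactants: 1 (4R,6R)-4-hydroxy-2,2,6-trimethylcyclohexanone (actinol)
Product: 2 (4R,6R)-4-(tert-butyldimethylsilyloxy)-2,2,6-trimethylcyclohexanone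
Conditions: TBSCl, imidazole, DMF, rt
Reagents that add atoms: tert-butyldimethylsilyl chloride, CC(C)(C)[Si](C)(C)Cl
Why: Silyl ether formation on the only hydroxyl; it masks the C3/C3' oxygen for the whole route and touches no stereocentre.

Step 2
Reactants: 2 (4R,6R)-4-(tert-butyldimethylsilyloxy)-2,2,6-trimethylcyclohexanone
Product: 4 (R)-4-(tert-butyldimethylsilyloxy)-2,6,6-trimethylcyclohex-1-en-1-yl trifluoromethanesulfonate, via lithium enolate 3 (not isolated)
Conditions: LiN(i-Pr)2, THF, −78 °C; then PhNTf2, −78 °C → rt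
Reagents that add atoms: N-phenylbis(trifluoromethanesulfonimide), O=S(=O)(N(c1ccccc1)S(=O)(=O)C(F)(F)F)C(F)(F)F
Why: Enol triflate formation; the ketone can enolise only toward C6 because C2 is quaternary, so one regioisomer should form, the C6 centre is erased on purpose and C4 is untouched.

Step 3
Reactants: 4 (R)-4-(tert-butyldimethylsilyloxy)-2,6,6-trimethylcyclohex-1-en-1-yl trifluoromethanesulfonate; 5 (E)-3-(tributylstannyl)prop-2-en-1-ol
Product: 6 (E)-3-[(R)-4-(tert-butyldimethylsilyloxy)-2,6,6-trimethylcyclohex-1-en-1-yl]prop-2-en-1-ol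
Conditions: Pd2(dba)3 (2.5 mol %), AsPh3 (20 mol %), NMP, 50 °C
Reagents that add atoms: compound 5, CCCC[Sn](CCCC)(CCCC)/C=C/CO
Why: Stille coupling of an alkenyl triflate with an (E)-alkenylstannane proceeds with retention of alkene geometry, the soft arsine ligand speeding transmetalation at the hindered triflate while the free hydroxyl is tolerated.

Step 4
Reactants: 6 (E)-3-[(R)-4-(tert-butyldimethylsilyloxy)-2,6,6-trimethylcyclohex-1-en-1-yl]prop-2-en-1-ol
Product: 7 [(2S,3S)-3-[(R)-4-(tert-butyldimethylsilyloxy)-2,6,6-trimethylcyclohex-1-en-1-yl]oxiran-2-yl]methanol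
Conditions: Ti(Oi-Pr)4 (10 mol %), L-(+)-diethyl tartrate (12 mol %), t-BuOOH, 4 Å MS, CH2Cl2, −20 °C
Reagents that add atoms: tert-butyl hydroperoxide, CC(C)(C)OO
Why: Sharpless asymmetric epoxidation acts only on the alkene of the allylic alcohol (the ring alkene is out of reach of titanium), and L-(+)-tartrate sets C7' and C8' as (2S,3S) by reagent control, as it does for other (E)-3-substituted allylic alcohols.

Step 5
Reactants: 7 [(2S,3S)-3-[(R)-4-(tert-butyldimethylsilyloxy)-2,6,6-trimethylcyclohex-1-en-1-yl]oxiran-2-yl]methanol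
Product: 8 [(2S,3S)-3-[(R)-4-(tert-butyldimethylsilyloxy)-2,6,6-trimethylcyclohex-1-en-1-yl]oxiran-2-yl]methyl pivalate
Conditions: PivCl, pyridine, DMAP (cat.), CH2Cl2, 0 °C
Reagents that add atoms: pivaloyl chloride, CC(C)(C)C(=O)Cl
Why: Esterification of the primary alcohol; the pivalate removes the free hydroxyl (no Payne migration or copper chelation later), inductively deactivates the C8'–O bond and is too hindered to act as a neighbouring group.

Step 6
Reactants: 8 [(2S,3S)-3-[(R)-4-(tert-butyldimethylsilyloxy)-2,6,6-trimethylcyclohex-1-en-1-yl]oxiran-2-yl]methyl pivalate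
Product: 9 [(2R,6S,7aR)-6-(tert-butyldimethylsilyloxy)-4,4,7a-trimethyl-2,4,5,6,7,7a-hexahydro-1-benzofuran-2-yl]methyl pivalate
Conditions: Cu(CF3COCHCOCF3)2 (5 mol %), PhMe, 80–110 °C, sealed tube, acid-free glassware
Reagents that add atoms: none
Why: The divalent copper Lewis acid binds the oxirane oxygen and ionises only the allylic C7'–O bond, giving a contact ion pair (cation spread over C7'–C6'–C5', tertiary at C5'; copper alkoxide still on C8') that collapses by O–C5' bond formation, a net 1,3-oxygen shift. The closest known reaction type is the Cu(CF3COCHCOCF3)2-catalysed ring expansion of vinyl oxiranes to 2,5-dihydrofurans. The ring O–C8'–C7'=C6'–C5' closes by a formally 5-endo-trig capture of the C5' terminus of the allyl cation by the C8' alkoxide, possible only from the s-cis conformer about C6'–C7'. The new stereocentre C5' is controlled by C7': in the s-cis conformer of the (7'S,8'S)-oxirane the C7'–O bond that overlaps the π system lies on the ring face opposite to the C3' silyloxy group, so suprafacial delivery gives 5'R with C9' trans to the C5' methyl, while C8' is never broken and C3' is a spectator. The step needs C7'–O rather than C8'–O cleavage and facial fidelity without rotation about C7'–C8'; these are secured by the allylic against non-allylic nature of the two oxirane carbons (C8' further deactivated by the pivaloyloxymethyl group), by the non-polar solvent that keeps the ion pair tight, and by the strain of the alternative cis-5',8' product.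

Step 7
Reactants: 9 [(2R,6S,7aR)-6-(tert-butyldimethylsilyloxy)-4,4,7a-trimethyl-2,4,5,6,7,7a-hexahydro-1-benzofuran-2-yl]methyl pivalate
Product: 10 [(2R,6S,7aR)-6-(tert-butyldimethylsilyloxy)-4,4,7a-trimethyl-2,4,5,6,7,7a-hexahydro-1-benzofuran-2-yl]methanol
Conditions: (i-Bu)2AlH, CH2Cl2, −78 °C; aq KNaC4H4O6
Reagents that add atoms: none
Why: Reductive ester cleavage by an aluminium hydride at low temperature frees the primary alcohol and leaves the silyl ether and the allylic ether intact.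

Step 8
Reactants: 10 [(2R,6S,7aR)-6-(tert-butyldimethylsilyloxy)-4,4,7a-trimethyl-2,4,5,6,7,7a-hexahydro-1-benzofuran-2-yl]methanol
Product: 11 (2R,6S,7aR)-6-(tert-butyldimethylsilyloxy)-4,4,7a-trimethyl-2,4,5,6,7,7a-hexahydro-1-benzofuran-2-carbaldehyde
Conditions: (n-Pr)4N[RuO4] (5 mol %), NMO, 4 Å MS, CH2Cl2, rt; used crude
Reagents that add atoms: none
Why: Ley–Griffith oxidation is neutral and should not epimerise C8', whose hydrogen is now both allylic and α to the carbonyl.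

Step 9
Reactants: 11 (2R,6S,7aR)-6-(tert-butyldimethylsilyloxy)-4,4,7a-trimethyl-2,4,5,6,7,7a-hexahydro-1-benzofuran-2-carbaldehyde
Product: 12 1-[(2R,6S,7aR)-6-(tert-butyldimethylsilyloxy)-4,4,7a-trimethyl-2,4,5,6,7,7a-hexahydro-1-benzofuran-2-yl]ethanol (both carbinol epimers)
Conditions: MeMgBr, THF, −78 °C; aq NH4Cl
Reagents that add atoms: methylmagnesium bromide, C[Mg]Br
Why: Grignard addition to the aldehyde outruns enolisation at −78 °C, and the new carbinol configuration is irrelevant because it is oxidised in the next step.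

Step 10
Reactants: 12 1-[(2R,6S,7aR)-6-(tert-butyldimethylsilyloxy)-4,4,7a-trimethyl-2,4,5,6,7,7a-hexahydro-1-benzofuran-2-yl]ethanol
Product: 13 1-[(2R,6S,7aR)-6-(tert-butyldimethylsilyloxy)-4,4,7a-trimethyl-2,4,5,6,7,7a-hexahydro-1-benzofuran-2-yl]ethanone
Conditions: (n-Pr)4N[RuO4] (5 mol %), NMO, 4 Å MS, CH2Cl2, rt
Reagents that add atoms: none
Why: Ley–Griffith oxidation of the secondary alcohol gives the C13 methyl ketone under neutral conditions that should keep C8' configurationally intact.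

Step 11
Reactants: 13 1-[(2R,6S,7aR)-6-(tert-butyldimethylsilyloxy)-4,4,7a-trimethyl-2,4,5,6,7,7a-hexahydro-1-benzofuran-2-yl]ethanone; 14 ethyl (triphenylphosphoranylidene)acetate
Product: 15 ethyl (E)-3-[(2R,6S,7aR)-6-(tert-butyldimethylsilyloxy)-4,4,7a-trimethyl-2,4,5,6,7,7a-hexahydro-1-benzofuran-2-yl]but-2-enoate
Conditions: PhMe, 90 °C
Reagents that add atoms: compound 14, CCOC(=O)C=P(c1ccccc1)(c1ccccc1)c1ccccc1
Why: Wittig olefination with a stabilised ylide is nearly non-basic, so the enolisable C8' centre should survive, and it places the ester trans to the larger α-oxygenated substituent to give the (E)-C9'=C10' alkene; α-alkoxy ketones are activated enough to react with such ylides on heating.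

Step 12
Reactants: 15 ethyl (E)-3-[(2R,6S,7aR)-6-(tert-butyldimethylsilyloxy)-4,4,7a-trimethyl-2,4,5,6,7,7a-hexahydro-1-benzofuran-2-yl]but-2-enoate
Product: 16 (E)-3-[(2R,6S,7aR)-6-(tert-butyldimethylsilyloxy)-4,4,7a-trimethyl-2,4,5,6,7,7a-hexahydro-1-benzofuran-2-yl]but-2-en-1-ol
Conditions: (i-Bu)2AlH, CH2Cl2, −78 °C; aq KNaC4H4O6
Reagents that add atoms: none
Why: Hydride 1,2-reduction of the conjugated ester gives the C15 allylic alcohol without touching the alkene geometry.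

Step 13
Reactants: 16 (E)-3-[(2R,6S,7aR)-6-(tert-butyldimethylsilyloxy)-4,4,7a-trimethyl-2,4,5,6,7,7a-hexahydro-1-benzofuran-2-yl]but-2-en-1-ol
Product: 18 [(E)-3-[(2R,6S,7aR)-6-(tert-butyldimethylsilyloxy)-4,4,7a-trimethyl-2,4,5,6,7,7a-hexahydro-1-benzofuran-2-yl]but-2-en-1-yl]triphenylphosphonium bromide, via allylic bromide 17 (not isolated)
Conditions: CBr4, PPh3, CH2Cl2, 0 °C; then PPh3, rt
Reagents that add atoms: carbon tetrabromide, BrC(Br)(Br)Br; triphenylphosphine, c1ccccc1P(c1ccccc1)c1ccccc1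
Why: Appel bromination of the primary allylic alcohol followed by SN2 quaternisation of PPh3 makes the Wittig salt under neutral conditions, avoiding the acid that would ionise the doubly allylic C8'–O bond.

Step 14
Reactants: 4 (R)-4-(tert-butyldimethylsilyloxy)-2,6,6-trimethylcyclohex-1-en-1-yl trifluoromethanesulfonate
Product: 19 methyl (R)-4-(tert-butyldimethylsilyloxy)-2,6,6-trimethylcyclohex-1-ene-1-carboxylate
Conditions: Pd(OAc)2 (5 mol %), PPh3 (10 mol %), CO (1 atm), MeOH, Et3N, DMF, 60 °C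
Reagents that add atoms: carbon monoxide, [C-]#[O+]; methanol, CO
Why: Palladium-catalysed alkoxycarbonylation of the alkenyl triflate (CO insertion, then methanolysis of the acylpalladium) installs C7 of the triol half.

Step 15
Reactants: 19 methyl (R)-4-(tert-butyldimethylsilyloxy)-2,6,6-trimethylcyclohex-1-ene-1-carboxylate
Product: 20 [(R)-4-(tert-butyldimethylsilyloxy)-2,6,6-trimethylcyclohex-1-en-1-yl]methanol
Conditions: (i-Bu)2AlH, CH2Cl2, −78 °C; aq KNaC4H4O6
Reagents that add atoms: none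
Why: Hydride reduction of the unsaturated ester gives the tetrasubstituted allylic alcohol needed for a directed epoxidation.

Step 16
Reactants: 20 [(R)-4-(tert-butyldimethylsilyloxy)-2,6,6-trimethylcyclohex-1-en-1-yl]methanol
Product: 21 [(1R,4S,6R)-4-(tert-butyldimethylsilyloxy)-2,2,6-trimethyl-7-oxabicyclo[4.1.0]heptan-1-yl]methanol
Conditions: Ti(Oi-Pr)4 (1.0 equiv), D-(−)-diethyl tartrate (1.2 equiv), t-BuOOH, 4 Å MS, CH2Cl2, −20 °C
Reagents that add atoms: tert-butyl hydroperoxide, CC(C)(C)OO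
Why: Sharpless asymmetric epoxidation under reagent control sets C5 and C6: D-(−)-tartrate delivers oxygen to the alkene face anti to the C3 silyloxy group, the same facial sense by which it gives (2R,3R)-epoxygeraniol.

Step 17
Reactants: 21 [(1R,4S,6R)-4-(tert-butyldimethylsilyloxy)-2,2,6-trimethyl-7-oxabicyclo[4.1.0]heptan-1-yl]methanol
Product: 22 (1S,4S,6R)-4-(tert-butyldimethylsilyloxy)-2,2,6-trimethyl-7-oxabicyclo[4.1.0]heptane-1-carbaldehyde
Conditions: (n-Pr)4N[RuO4] (5 mol %), NMO, 4 Å MS, CH2Cl2, rt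
Reagents that add atoms: none
Why: Ley–Griffith oxidation gives the epoxy aldehyde, which cannot epimerise because the formyl group sits on a fully substituted oxirane carbon.

Step 18
Reactants: 22 (1S,4S,6R)-4-(tert-butyldimethylsilyloxy)-2,2,6-trimethyl-7-oxabicyclo[4.1.0]heptane-1-carbaldehyde; 23 ethyl (E)-4-(diethoxyphosphoryl)-3-methylbut-2-enoate
Product: 25 ethyl (2E,4E)-5-[(1S,4S,6R)-4-(tert-butyldimethylsilyloxy)-2,2,6-trimethyl-7-oxabicyclo[4.1.0]heptan-1-yl]-3-methylpenta-2,4-dienoate, via sodium phosphonate anion 24 (not isolated)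
Conditions: NaH, THF, 0 °C; then 22, 0 °C → rt
Reagents that add atoms: compound 23, CCOC(=O)/C=C(\C)CP(=O)(OCC)OCC
Why: Horner–Wadsworth–Emmons olefination of the non-enolisable aldehyde with the vinylogous C5 phosphonate should give the (7E,9E)-dienoate, any minor 9Z isomer being removed by chromatography.

Step 19
Reactants: 25 ethyl (2E,4E)-5-[(1S,4S,6R)-4-(tert-butyldimethylsilyloxy)-2,2,6-trimethyl-7-oxabicyclo[4.1.0]heptan-1-yl]-3-methylpenta-2,4-dienoate
Product: 26 ethyl (2E,4E)-5-[(3aS,6S,7aR)-6-(tert-butyldimethylsilyloxy)-4,4,7a-trimethyl-2-oxohexahydro-1,3-benzodioxol-3a-yl]-3-methylpenta-2,4-dienoate (cis-fused cyclic carbonate)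
Conditions: Pd2(dba)3·CHCl3 (2.5 mol %), P(Oi-Pr)3 (15 mol %), CO2 (1 atm), THF, 0 °C → rt
Reagents that add atoms: carbon dioxide, O=C=O
Why: Tsuji–Trost-type opening of the vinyl oxirane under CO2: zerovalent palladium ionises the allylic C6–O bond with inversion, the C5 alkoxide takes up CO2 and the carbonate re-attacks C6 anti to palladium, so the double inversion returns oxygen to its original face and gives the cis-5,6-carbonate (C5–O is never broken).

Step 20
Reactants: 26 ethyl (2E,4E)-5-[(3aS,6S,7aR)-6-(tert-butyldimethylsilyloxy)-4,4,7a-trimethyl-2-oxohexahydro-1,3-benzodioxol-3a-yl]-3-methylpenta-2,4-dienoate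
Product: 27 (1S,2R,4S)-4-(tert-butyldimethylsilyloxy)-1-[(1E,3E)-5-hydroxy-3-methylpenta-1,3-dien-1-yl]-2,6,6-trimethylcyclohexane-1,2-diol
Conditions: LiAlH4, THF, 0 °C; aq KNaC4H4O6
Reagents that add atoms: none
Why: Hydride reduction converts the conjugated ester into the allylic alcohol and the cyclic carbonate into the free cis-diol in one operation, so the later ylide carries no leaving group at C6.

Step 21
Reactants: 27 (1S,2R,4S)-4-(tert-butyldimethylsilyloxy)-1-[(1E,3E)-5-hydroxy-3-methylpenta-1,3-dien-1-yl]-2,6,6-trimethylcyclohexane-1,2-diol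
Product: 29 [(2E,4E)-5-[(1S,2R,4S)-4-(tert-butyldimethylsilyloxy)-1,2-dihydroxy-2,6,6-trimethylcyclohexyl]-3-methylpenta-2,4-dien-1-yl]triphenylphosphonium bromide, via allylic bromide 28 (not isolated)
Conditions: CBr4, PPh3, CH2Cl2, −20 °C; then PPh3, rt
Reagents that add atoms: carbon tetrabromide, BrC(Br)(Br)Br; triphenylphosphine, c1ccccc1P(c1ccccc1)c1ccccc1
Why: Appel bromination is selective for the primary allylic hydroxyl because both tertiary hydroxyls are too hindered, and quaternisation of PPh3 gives the salt without acid that could ionise the tertiary allylic C6–OH.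

Step 22
Reactants: 18 [(E)-3-[(2R,6S,7aR)-6-(tert-butyldimethylsilyloxy)-4,4,7a-trimethyl-2,4,5,6,7,7a-hexahydro-1-benzofuran-2-yl]but-2-en-1-yl]triphenylphosphonium bromide; 30 (2E,4E,6E)-2,7-dimethylocta-2,4,6-trienedial
Product: 32 (2E,4E,6E,8E,10E)-11-[(2R,6S,7aR)-6-(tert-butyldimethylsilyloxy)-4,4,7a-trimethyl-2,4,5,6,7,7a-hexahydro-1-benzofuran-2-yl]-2,7-dimethyldodeca-2,4,6,8,10-pentaenal, via phosphorus ylide 31 (not isolated)
Conditions: NaOMe, 30 (3 equiv), MeOH/CH2Cl2, 0 °C → rt; then EtOAc, 70 °C, dark, argon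
Reagents that add atoms: compound 30, O=C/C(C)=C/C=C/C=C(\C)C=O
Why: Wittig olefination of the allylic ylide with one formyl group of the excess symmetrical dialdehyde builds C11'=C12', and the hindered (Z) isomer should equilibrate to (E) on gentle heating.

Step 23
Reactants: 29 [(2E,4E)-5-[(1S,2R,4S)-4-(tert-butyldimethylsilyloxy)-1,2-dihydroxy-2,6,6-trimethylcyclohexyl]-3-methylpenta-2,4-dien-1-yl]triphenylphosphonium bromide; 32 (2E,4E,6E,8E,10E)-11-[(2R,6S,7aR)-6-(tert-butyldimethylsilyloxy)-4,4,7a-trimethyl-2,4,5,6,7,7a-hexahydro-1-benzofuran-2-yl]-2,7-dimethyldodeca-2,4,6,8,10-pentaenal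
Product: 34 (3S,5R,6S,3'S,5'R,8'R)-3,3'-bis(tert-butyldimethylsilyloxy)-5',8'-epoxy-5,6,5',8'-tetrahydro-β,β-carotene-5,6-diol, via phosphorus ylide 33 (not isolated)
Conditions: NaOMe, MeOH/CH2Cl2, rt; then EtOAc, 70 °C, dark, argon
Reagents that add atoms: none
Why: The second Wittig olefination builds C11=C12 and completes the C40 chain; the free tertiary hydroxyls are poor leaving groups and are tolerated, and heating should bring the new alkene to (E).

Step 24
Reactants: 34 (3S,5R,6S,3'S,5'R,8'R)-3,3'-bis(tert-butyldimethylsilyloxy)-5',8'-epoxy-5,6,5',8'-tetrahydro-β,β-carotene-5,6-diol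
Product: 35 (3S,5R,6S,3'S,5'R,8'R)-5',8'-epoxy-5,6,5',8'-tetrahydro-β,β-carotene-3,5,6,3'-tetrol (CNP0210286.4)
Conditions: Bu4NF, THF, 0 °C → rt, dark, argon
Reagents that add atoms: none
Why: Fluoride desilylation removes both silyl ethers under non-acidic conditions, so neither the C8' furanoid centre nor the tertiary allylic C6–OH can ionise.

Compound list
1 | (4R,6R)-4-hydroxy-2,2,6-trimethylcyclohexanone (actinol) | O=C1C(C)(C)C[C@H](O)C[C@H]1C | starting material
2 | (4R,6R)-4-(tert-butyldimethylsilyloxy)-2,2,6-trimethylcyclohexanone | O=C1C(C)(C)C[C@H](O[Si](C)(C)C(C)(C)C)C[C@H]1C | intermediate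
3 | lithium (R)-4-(tert-butyldimethylsilyloxy)-2,6,6-trimethylcyclohex-1-en-1-olate | [Li+].[O-]C1=C(C)C[C@@H](O[Si](C)(C)C(C)(C)C)CC1(C)C | intermediate
4 | (R)-4-(tert-butyldimethylsilyloxy)-2,6,6-trimethylcyclohex-1-en-1-yl trifluoromethanesulfonate | O=S(=O)(OC1=C(C)C[C@@H](O[Si](C)(C)C(C)(C)C)CC1(C)C)C(F)(F)F | intermediate
5 | (E)-3-(tributylstannyl)prop-2-en-1-ol | CCCC[Sn](CCCC)(CCCC)/C=C/CO | starting material
6 | (E)-3-[(R)-4-(tert-butyldimethylsilyloxy)-2,6,6-trimethylcyclohex-1-en-1-yl]prop-2-en-1-ol | OC/C=C/C1=C(C)C[C@@H](O[Si](C)(C)C(C)(C)C)CC1(C)C | intermediate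
7 | [(2S,3S)-3-[(R)-4-(tert-butyldimethylsilyloxy)-2,6,6-trimethylcyclohex-1-en-1-yl]oxiran-2-yl]methanol | OC[C@@H]1O[C@H]1C2=C(C)C[C@@H](O[Si](C)(C)C(C)(C)C)CC2(C)C | intermediate
8 | [(2S,3S)-3-[(R)-4-(tert-butyldimethylsilyloxy)-2,6,6-trimethylcyclohex-1-en-1-yl]oxiran-2-yl]methyl pivalate | CC(C)(C)C(=O)OC[C@@H]1O[C@H]1C2=C(C)C[C@@H](O[Si](C)(C)C(C)(C)C)CC2(C)C | intermediate
9 | [(2R,6S,7aR)-6-(tert-butyldimethylsilyloxy)-4,4,7a-trimethyl-2,4,5,6,7,7a-hexahydro-1-benzofuran-2-yl]methyl pivalate | CC(C)(C)C(=O)OC[C@H]1C=C2C(C)(C)C[C@H](O[Si](C)(C)C(C)(C)C)C[C@@]2(C)O1 | intermediate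
10 | [(2R,6S,7aR)-6-(tert-butyldimethylsilyloxy)-4,4,7a-trimethyl-2,4,5,6,7,7a-hexahydro-1-benzofuran-2-yl]methanol | OC[C@H]1C=C2C(C)(C)C[C@H](O[Si](C)(C)C(C)(C)C)C[C@@]2(C)O1 | intermediate
11 | (2R,6S,7aR)-6-(tert-butyldimethylsilyloxy)-4,4,7a-trimethyl-2,4,5,6,7,7a-hexahydro-1-benzofuran-2-carbaldehyde | O=C[C@H]1C=C2C(C)(C)C[C@H](O[Si](C)(C)C(C)(C)C)C[C@@]2(C)O1 | intermediate
12 | 1-[(2R,6S,7aR)-6-(tert-butyldimethylsilyloxy)-4,4,7a-trimethyl-2,4,5,6,7,7a-hexahydro-1-benzofuran-2-yl]ethanol, both carbinol epimers | CC(O)[C@H]1C=C2C(C)(C)C[C@H](O[Si](C)(C)C(C)(C)C)C[C@@]2(C)O1 | intermediate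
13 | 1-[(2R,6S,7aR)-6-(tert-butyldimethylsilyloxy)-4,4,7a-trimethyl-2,4,5,6,7,7a-hexahydro-1-benzofuran-2-yl]ethanone | CC(=O)[C@H]1C=C2C(C)(C)C[C@H](O[Si](C)(C)C(C)(C)C)C[C@@]2(C)O1 | intermediate
14 | ethyl (triphenylphosphoranylidene)acetate | CCOC(=O)C=P(c1ccccc1)(c1ccccc1)c1ccccc1 | starting material
15 | ethyl (E)-3-[(2R,6S,7aR)-6-(tert-butyldimethylsilyloxy)-4,4,7a-trimethyl-2,4,5,6,7,7a-hexahydro-1-benzofuran-2-yl]but-2-enoate | CCOC(=O)/C=C(\C)[C@H]1C=C2C(C)(C)C[C@H](O[Si](C)(C)C(C)(C)C)C[C@@]2(C)O1 | intermediate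
16 | (E)-3-[(2R,6S,7aR)-6-(tert-butyldimethylsilyloxy)-4,4,7a-trimethyl-2,4,5,6,7,7a-hexahydro-1-benzofuran-2-yl]but-2-en-1-ol | OC/C=C(\C)[C@H]1C=C2C(C)(C)C[C@H](O[Si](C)(C)C(C)(C)C)C[C@@]2(C)O1 | intermediate
17 | (2R,6S,7aR)-2-[(E)-4-bromobut-2-en-2-yl]-6-(tert-butyldimethylsilyloxy)-4,4,7a-trimethyl-2,4,5,6,7,7a-hexahydro-1-benzofuran | BrC/C=C(\C)[C@H]1C=C2C(C)(C)C[C@H](O[Si](C)(C)C(C)(C)C)C[C@@]2(C)O1 | intermediate
18 | [(E)-3-[(2R,6S,7aR)-6-(tert-butyldimethylsilyloxy)-4,4,7a-trimethyl-2,4,5,6,7,7a-hexahydro-1-benzofuran-2-yl]but-2-en-1-yl]triphenylphosphonium bromide | [Br-].c1ccccc1[P+](c1ccccc1)(c1ccccc1)C/C=C(\C)[C@H]1C=C2C(C)(C)C[C@H](O[Si](C)(C)C(C)(C)C)C[C@@]2(C)O1 | intermediate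
19 | methyl (R)-4-(tert-butyldimethylsilyloxy)-2,6,6-trimethylcyclohex-1-ene-1-carboxylate | COC(=O)C1=C(C)C[C@@H](O[Si](C)(C)C(C)(C)C)CC1(C)C | intermediate
20 | [(R)-4-(tert-butyldimethylsilyloxy)-2,6,6-trimethylcyclohex-1-en-1-yl]methanol | OCC1=C(C)C[C@@H](O[Si](C)(C)C(C)(C)C)CC1(C)C | intermediate
21 | [(1R,4S,6R)-4-(tert-butyldimethylsilyloxy)-2,2,6-trimethyl-7-oxabicyclo[4.1.0]heptan-1-yl]methanol (oxirane oxygen trans to the silyloxy group) | OC[C@]12C(C)(C)C[C@H](O[Si](C)(C)C(C)(C)C)C[C@@]1(C)O2 | intermediate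
22 | (1S,4S,6R)-4-(tert-butyldimethylsilyloxy)-2,2,6-trimethyl-7-oxabicyclo[4.1.0]heptane-1-carbaldehyde | O=C[C@]12C(C)(C)C[C@H](O[Si](C)(C)C(C)(C)C)C[C@@]1(C)O2 | intermediate
23 | ethyl (E)-4-(diethoxyphosphoryl)-3-methylbut-2-enoate | CCOC(=O)/C=C(\C)CP(=O)(OCC)OCC | starting material
24 | sodium salt of the C4 carbanion of 23 | [Na+].CCOC(=O)/C=C(\C)[CH-]P(=O)(OCC)OCC | intermediate
25 | ethyl (2E,4E)-5-[(1S,4S,6R)-4-(tert-butyldimethylsilyloxy)-2,2,6-trimethyl-7-oxabicyclo[4.1.0]heptan-1-yl]-3-methylpenta-2,4-dienoate | CCOC(=O)/C=C(C)/C=C/[C@]12C(C)(C)C[C@H](O[Si](C)(C)C(C)(C)C)C[C@@]1(C)O2 | intermediate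
26 | ethyl (2E,4E)-5-[(3aS,6S,7aR)-6-(tert-butyldimethylsilyloxy)-4,4,7a-trimethyl-2-oxohexahydro-1,3-benzodioxol-3a-yl]-3-methylpenta-2,4-dienoate (cis-fused carbonate, both oxygens trans to the silyloxy group) | CCOC(=O)/C=C(C)/C=C/[C@]1(OC(=O)O2)C(C)(C)C[C@H](O[Si](C)(C)C(C)(C)C)C[C@]12C | intermediate
27 | (1S,2R,4S)-4-(tert-butyldimethylsilyloxy)-1-[(1E,3E)-5-hydroxy-3-methylpenta-1,3-dien-1-yl]-2,6,6-trimethylcyclohexane-1,2-diol | OC/C=C(C)/C=C/[C@]1(O)C(C)(C)C[C@H](O[Si](C)(C)C(C)(C)C)C[C@@]1(C)O | intermediate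
28 | (1S,2R,4S)-1-[(1E,3E)-5-bromo-3-methylpenta-1,3-dien-1-yl]-4-(tert-butyldimethylsilyloxy)-2,6,6-trimethylcyclohexane-1,2-diol | BrC/C=C(C)/C=C/[C@]1(O)C(C)(C)C[C@H](O[Si](C)(C)C(C)(C)C)C[C@@]1(C)O | intermediate
29 | [(2E,4E)-5-[(1S,2R,4S)-4-(tert-butyldimethylsilyloxy)-1,2-dihydroxy-2,6,6-trimethylcyclohexyl]-3-methylpenta-2,4-dien-1-yl]triphenylphosphonium bromide | [Br-].c1ccccc1[P+](c1ccccc1)(c1ccccc1)C/C=C(C)/C=C/[C@]1(O)C(C)(C)C[C@H](O[Si](C)(C)C(C)(C)C)C[C@@]1(C)O | intermediate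
30 | (2E,4E,6E)-2,7-dimethylocta-2,4,6-trienedial | O=C/C(C)=C/C=C/C=C(\C)C=O | starting material
31 | ylide of 18 (deprotonated at C11') | c1ccccc1P(=C/C=C(\C)[C@H]1C=C2C(C)(C)C[C@H](O[Si](C)(C)C(C)(C)C)C[C@@]2(C)O1)(c1ccccc1)c1ccccc1 | intermediate
32 | (2E,4E,6E,8E,10E)-11-[(2R,6S,7aR)-6-(tert-butyldimethylsilyloxy)-4,4,7a-trimethyl-2,4,5,6,7,7a-hexahydro-1-benzofuran-2-yl]-2,7-dimethyldodeca-2,4,6,8,10-pentaenal | O=C/C(C)=C/C=C/C=C(C)/C=C/C=C(\C)[C@H]1C=C2C(C)(C)C[C@H](O[Si](C)(C)C(C)(C)C)C[C@@]2(C)O1 | intermediate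
33 | ylide of 29 (deprotonated at C11) | c1ccccc1P(=C/C=C(C)/C=C/[C@]1(O)C(C)(C)C[C@H](O[Si](C)(C)C(C)(C)C)C[C@@]1(C)O)(c1ccccc1)c1ccccc1 | intermediate
34 | (3S,5R,6S,3'S,5'R,8'R)-3,3'-bis(tert-butyldimethylsilyloxy)-5',8'-epoxy-5,6,5',8'-tetrahydro-β,β-carotene-5,6-diol | CC(/C=C/C=C(C)/C=C/[C@]1(O)C(C)(C)C[C@H](O[Si](C)(C)C(C)(C)C)C[C@@]1(C)O)=C\C=C\C=C(C)\C=C\C=C(/C)[C@H]1C=C2C(C)(C)C[C@H](O[Si](C)(C)C(C)(C)C)C[C@@]2(C)O1 | intermediate
35 | (3S,5R,6S,3'S,5'R,8'R)-5',8'-epoxy-5,6,5',8'-tetrahydro-β,β-carotene-3,5,6,3'-tetrol | CC(/C=C/C=C(C)/C=C/[C@]1(O)C(C)(C)C[C@H](O)C[C@@]1(C)O)=C\C=C\C=C(C)\C=C\C=C(/C)[C@H]1C=C2C(C)(C)C[C@H](O)C[C@@]2(C)O1 | target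

Total step count: 24.
Longest linear sequence: 16 steps (steps 1–13, then 22, 23, 24); the triol branch (steps 1, 2, 14–21, 23, 24) is 12 steps long.

Steps most likely to fail

Step 6. The allyl cation may lose a proton from the C5' methyl or from C4' (elimination to a triene), or a hydride may shift from C8' to give a carbonyl compound, before the oxygen closes on C5'. Rotation about C7'–C8' within the ion pair would erode facial fidelity at C5'. Fallback (acid-catalysed 5,6-epoxide to 5,8-furanoxide rearrangement, a different bond-forming logic): it sets out from 25. Reduction with (i-Bu)2AlH would give the epoxy dienol (2E,4E)-5-[(1S,4S,6R)-4-(tert-butyldimethylsilyloxy)-2,2,6-trimethyl-7-oxabicyclo[4.1.0]heptan-1-yl]-3-methylpenta-2,4-dien-1-ol F1. A catalytic amount of pyridinium p-toluenesulfonate in CH2Cl2 at 0 °C would then open the oxirane at C6 and let the C5 oxygen close on C8. This keeps the 5R centre but forms both C8 epimers, namely 16 and its epimer (E)-3-[(2S,6S,7aR)-6-(tert-butyldimethylsilyloxy)-4,4,7a-trimethyl-2,4,5,6,7,7a-hexahydro-1-benzofuran-2-yl]but-2-en-1-ol F2, to be separated by chromatography. The route is rejoined at 16 (before step 13).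

Step 19. Ionisation of the hindered, fully substituted oxirane by zerovalent palladium may be sluggish, or the allylpalladium intermediate may eliminate or lose its facial integrity before the carbonate closes. Fallback (carbonyl addition in place of epoxide opening): it sets out from 22. A Wharton transposition (N2H4·H2O, catalytic AcOH, MeOH) would give (1R,5S)-5-(tert-butyldimethylsilyloxy)-1,3,3-trimethyl-2-methylidenecyclohexan-1-ol F3 with the C5–O bond intact. Ozonolysis (O3, CH2Cl2/MeOH, −78 °C; Me2S) would give (2R,4S)-4-(tert-butyldimethylsilyloxy)-2-hydroxy-2,6,6-trimethylcyclohexan-1-one F4. Addition of excess dilithiated (E)-3-methylpent-2-en-4-yn-1-ol (commercial; n-BuLi, THF, −78 → 0 °C) should occur axially, anti to the axial C5 oxygen and away from the axial C1 methyl (Felkin–Anh sense). This would give (1R,2R,4S)-4-(tert-butyldimethylsilyloxy)-1-[(E)-5-hydroxy-3-methylpent-3-en-1-yn-1-yl]-2,6,6-trimethylcyclohexane-1,2-diol F5 with the 6-OH cis to the 5-OH. Hydroxyl-directed trans-hydroalumination with NaAlH2(OCH2CH2OMe)2 would then give the (7E)-diene, and the route is rejoined at 27 (before step 21).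

Step 11. Olefination of the hindered ketone may be slow, and prolonged heating could allow enolisation at C8' (epimerisation, or migration of the C6'=C7' alkene into conjugation) and incomplete E selectivity. Fallback (organometallic addition and allylic transposition in place of carbonyl olefination): it sets out from 13. Vinylmagnesium bromide (THF, −78 °C) would give the tertiary carbinol 2-[(2R,6S,7aR)-6-(tert-butyldimethylsilyloxy)-4,4,7a-trimethyl-2,4,5,6,7,7a-hexahydro-1-benzofuran-2-yl]but-3-en-2-ol F6 (both carbinol epimers). Brief treatment with PPh3·HBr in MeOH/CH2Cl2 at 0 °C would convert it, by SN1'-type allylic transposition, into the primary phosphonium salt, mainly (E), to be purified by crystallisation. The route is rejoined at 18 (before step 22), bypassing steps 11–13.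

Further compounds
F1 | step 6 | (2E,4E)-5-[(1S,4S,6R)-4-(tert-butyldimethylsilyloxy)-2,2,6-trimethyl-7-oxabicyclo[4.1.0]heptan-1-yl]-3-methylpenta-2,4-dien-1-ol | OC/C=C(C)/C=C/[C@]12C(C)(C)C[C@H](O[Si](C)(C)C(C)(C)C)C[C@@]1(C)O2
F2 | step 6 | (E)-3-[(2S,6S,7aR)-6-(tert-butyldimethylsilyloxy)-4,4,7a-trimethyl-2,4,5,6,7,7a-hexahydro-1-benzofuran-2-yl]but-2-en-1-ol | OC/C=C(\C)[C@@H]1C=C2C(C)(C)C[C@H](O[Si](C)(C)C(C)(C)C)C[C@@]2(C)O1
F3 | step 19 | (1R,5S)-5-(tert-butyldimethylsilyloxy)-1,3,3-trimethyl-2-methylidenecyclohexan-1-ol | C=C1C(C)(C)C[C@H](O[Si](C)(C)C(C)(C)C)C[C@@]1(C)O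
F4 | step 19 | (2R,4S)-4-(tert-butyldimethylsilyloxy)-2-hydroxy-2,6,6-trimethylcyclohexan-1-one | O=C1C(C)(C)C[C@H](O[Si](C)(C)C(C)(C)C)C[C@@]1(C)O
F5 | step 19 | (1R,2R,4S)-4-(tert-butyldimethylsilyloxy)-1-[(E)-5-hydroxy-3-methylpent-3-en-1-yn-1-yl]-2,6,6-trimethylcyclohexane-1,2-diol | OC/C=C(C)/C#C[C@]1(O)C(C)(C)C[C@H](O[Si](C)(C)C(C)(C)C)C[C@@]1(C)O
F6 | step 11 | 2-[(2R,6S,7aR)-6-(tert-butyldimethylsilyloxy)-4,4,7a-trimethyl-2,4,5,6,7,7a-hexahydro-1-benzofuran-2-yl]but-3-en-2-ol (both carbinol epimers) | C=CC(C)(O)[C@H]1C=C2C(C)(C)C[C@H](O[Si](C)(C)C(C)(C)C)C[C@@]2(C)O1
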